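Partner both makes target and destroys it, and dividing one of those rates by the other removes time from the problem.

common to all: time 6.0 h
- south-west: substrate 0.32 M (fed, over 80 min); partner 1.05 equiv; temperature 110 °C; all else is in the flask from the start; the feed brings no volume worth counting
- north: substrate 0.32 M (fed, over 80 min); partner 1.05 equiv; the addition at 90 °C, then warmed to 110 °C; the feed brings no volume worth counting
- east: substrate 0.32 M; partner 1.05 equiv (in portions, 3, over 80 min); temperature 110 °C; first portion at the start, last at 80 min
- south-east: substrate 0.32 M; partner 1.05 equiv (fed, over 80 min); temperature 110 °C; all else is in the flask from the start; the feed brings no volume worth counting

- the flask with the highest amount of target, in percent of the substrate charged ("all alike" if they lie within 1.5 percentage points) (south-west / north / east / south-east / all alike)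
- final target, as a percentage of the substrate charged, in south-west
- final target, as a percentage of the substrate charged, in north
- final target, as a percentage of the substrate charged, in east
- final target, as a percentage of the substrate charged, in south-east

- all constants are for 110 °C and move with temperature by the activation energies and enthalpies

    partner + target → over-reaction product (k1 = 0.14 /M/min, Ea1 = 83.0 kJ/mol)
    substrate ⇌ open intermediate (K2 = 9.0, k2 = 0.011 /min, Ea2 = 110 kJ/mol, ΔH2 = −2.00 kJ/mol)
    partner → second intermediate (k3 = 0.0081 /min, Ea3 = 128 kJ/mol)
    open intermediate + second intermediate → target (k4 = 0.70 /M/min, Ea4 = 79.0 kJ/mol)
    (constants at 110 °C)

Each time below is the inverse of a rate constant at the reference temperature. The two bimolecular steps are taken at the substrate's charge concentration.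

| Step | Time |
|---|---|
| substrate opens | 90.9 min |
| partner becomes second intermediate | 123 min |
| second intermediate meets open intermediate | 4.46 min |
| target meets partner | 22.3 min |

The third row is much shorter than the second. So, with open intermediate at hand, second intermediate is taken up as it forms, which is the steady-state approximation. Target then forms at m·P, where m is the constant of the second row and P is partner. Target is lost at l·P·T, where l is the constant of the fourth row and T is target. Both rates carry P, so their ratio holds no time, and T climbs towards m/l, or 0.0579 M. This target ceiling, m/l as a percentage of the substrate charged, is 18.1 %.

The first row is shorter than the second. In east and south-east, substrate is present from the start and partner comes in parts, so open intermediate should stay ahead. My reckoning for east is 18.1 %, and for south-east 18.1 %.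

South-west differs. Substrate arrives over 80 min while partner is already there, so second intermediate can build up, and what has built up becomes target later, when less partner stands. The ceiling does not count this stock. As a crude guess, I raise the ceiling by the fraction m·t, where t is the feed time, here 0.648. That gives south-west 29.8 %. North has its addition in the cold, and I give it half of that allowance, again a guess, so north comes to 23.9 %. My choice is south-west.

The forecast also names south-west, with 31 % there, 24 % in north, 20 % in east and 20.5 % in south-east, on the ground that “Only intermediate still held when partner runs out adds beyond that ceiling”; its south-west figure is above mine.

The simulation puts south-west first, with 33.8 % there, 24.6 % in north, 20.7 % in east and 20.9 % in south-east. East ends 2.6 percentage points above the ceiling. In south-west, the rate at which partner becomes second intermediate, over the rate at which it goes to over-reaction product, is m·P/(l·P·T), which is the ceiling over target. That ratio stands at 0.92 after 1.70 h and falls to 0.53 after 6.00 h. South-west's final target stands at 1.87 times the ceiling.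

The numbers of this flask belong to no real substance; no experiment stands behind them.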